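**Retrosynthetic overview**
- The bicyclo[3.2.1]oct-3-ene-2,8-dione is cut at both bonds of its two-carbon bridge in one operation: a dearomative (3+2) annulation of C2/C10a of one resorcinol ring of pallidol di-O-acetate with the C7–C8 unit of 3,5-di-O-acetylresveratrol.
- The key C–C bond (resorcinol C2 to the stilbene carbon bearing the diacetoxyphenyl ring) joins two normally nucleophilic carbons: two-electron oxidation of the para-phenol makes the stilbene carbon a vinylogous enolonium (phenoxenium), and the tethered quinone methide then closes on C10a.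
- Pallidol di-O-acetate comes from a double 5-exo Friedel–Crafts cyclisation of a C2-symmetric (2S,3S)-1,4-diol.
- The diol comes from a bis-thioester and two molecules of an arylboronic acid; its central C–C bond and both stereocentres come from an auxiliary-controlled oxidative homocoupling of two molecules of an arylacetyl imide enolate.
- Ring order: indane, then second indane (cis-bicyclo[3.3.0]octane, step 7), then cyclopentanone and bridged cyclohexenedione together (step 9).

Assumption: the target is the stereoisomer written in the given SMILES; pallidol-type compounds carry indeno[2,1-a]indene locants (O at C1, C3, C6, C8; aryl at C5, C10; ring-fusion H at C4b, C9b; C2 lies between the two oxygens of one ring; C10a is the ring carbon bonded to C10).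

**Step 1**
Reactants: 1 3,5-dimethoxyphenylacetic acid; 2 (S)-4-benzyloxazolidin-2-one
Product: 4 (S)-4-benzyl-3-[(3,5-dimethoxyphenyl)acetyl]oxazolidin-2-one, via mixed pivalic anhydride 3 (not isolated)
Conditions: PivCl, Et3N, THF, −20 °C; then 2, LiCl, rt
Reagents that add atoms: none
Why: One-pot mixed-anhydride N-acylation of the oxazolidinone (Evans auxiliary attachment); no new stereocentre forms and the auxiliary centre is untouched.

**Step 2**
Reactants: 4 (S)-4-benzyl-3-[(3,5-dimethoxyphenyl)acetyl]oxazolidin-2-one (two molecules of 4 are joined per molecule of 7)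
Product: 7 3,3'-[(2S,3S)-2,3-bis(3,5-dimethoxyphenyl)butanedioyl]bis[(S)-4-benzyloxazolidin-2-one], via lithium Z-enolate 5 (not isolated), via trichlorotitanium Z-enolate 6 (not isolated)
Conditions: LiN(iPr)2 (1.05 equiv per 4), THF, −78 °C; then TiCl4 (1.1 equiv per 4), −78 °C to rt
Reagents that add atoms: second molecule of 4 (S)-4-benzyl-3-[(3,5-dimethoxyphenyl)acetyl]oxazolidin-2-one, COc1cc(CC(=O)N2[C@@H](Cc3ccccc3)COC2=O)cc(OC)c1
Why: Oxidative enolate homocoupling: two nucleophilic α-carbons are joined after one-electron oxidation of each enolate by tetravalent titanium, which leaves as trivalent titanium. Each chelated Z-enolate bonds on the face anti to the benzyl group (the facial sense of Evans alkylation), which for an arylacetyl imide of the S auxiliary gives S at both carbons and hence the C2-symmetric (2S,3S) dimer.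

**Step 3**
Reactants: 7 3,3'-[(2S,3S)-2,3-bis(3,5-dimethoxyphenyl)butanedioyl]bis[(S)-4-benzyloxazolidin-2-one]
Product: 8 S,S'-diethyl (2S,3S)-2,3-bis(3,5-dimethoxyphenyl)butanebis(thioate)
Conditions: NaSEt (2.2 equiv), THF, −20 °C; then H2O
Reagents that add atoms: sodium ethanethiolate, [Na+].[S-]CC; second equivalent of sodium ethanethiolate, [Na+].[S-]CC
Why: Thiolate transacylation at each exocyclic imide carbonyl releases both auxiliaries; the weakly basic thiolate at low temperature leaves the two α-aryl stereocentres intact.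

**Step 4**
Reactants: 8 S,S'-diethyl (2S,3S)-2,3-bis(3,5-dimethoxyphenyl)butanebis(thioate)
Product: 9 S,S'-diethyl (2S,3S)-2,3-bis(3,5-dihydroxyphenyl)butanebis(thioate)
Conditions: BBr3, CH2Cl2, −78 to 0 °C; then H2O
Reagents that add atoms: none
Why: Lewis-acid cleavage of the four aryl methyl ethers; thioesters are poor Lewis bases and should survive at low temperature, and no base is present to epimerise the α-centres.

**Step 5**
Reactants: 9 S,S'-diethyl (2S,3S)-2,3-bis(3,5-dihydroxyphenyl)butanebis(thioate); 10 4-acetoxyphenylboronic acid (3 equiv used, two molecules incorporated)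
Product: 11 (2S,3S)-1,4-bis(4-acetoxyphenyl)-2,3-bis(3,5-dihydroxyphenyl)butane-1,4-dione
Conditions: Pd2(dba)3 (5 mol%), P(2-furyl)3, Cu(O2CC4H3S) (copper thiophene-2-carboxylate, 3 equiv), THF, 50 °C
Reagents that add atoms: second equivalent of 10 4-acetoxyphenylboronic acid, CC(=O)Oc1ccc(B(O)O)cc1
Why: Twofold Liebeskind–Srogl thioester–boronic acid ketone synthesis, one aryl group per thioester; it runs without added base, so the acidic α-aryl centres are not epimerised and free phenols and aryl acetates are tolerated.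

**Step 6**
Reactants: 11 (2S,3S)-1,4-bis(4-acetoxyphenyl)-2,3-bis(3,5-dihydroxyphenyl)butane-1,4-dione
Product: 12 (2S,3S)-1,4-bis(4-acetoxyphenyl)-2,3-bis(3,5-dihydroxyphenyl)butane-1,4-diol (epimer mixture at C1 and C4)
Conditions: NaBH4, CeCl3·7H2O, MeOH/THF, −40 °C
Reagents that add atoms: none
Why: Luche reduction is fast and weakly basic, so C2/C3 are preserved and the aryl acetates survive; the carbinol configuration does not matter because both carbinols are ionised in step 7.

**Step 7**
Reactants: 12 (2S,3S)-1,4-bis(4-acetoxyphenyl)-2,3-bis(3,5-dihydroxyphenyl)butane-1,4-diol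
Product: 14 pallidol di-O-acetate [(4bR,5R,9bR,10R)-5,10-bis(4-acetoxyphenyl)-4b,5,9b,10-tetrahydroindeno[2,1-a]indene-1,3,6,8-tetrol], via monocyclised indanyl carbinol 13 (not isolated)
Conditions: TfOH (10 mol%), HFIP (0.01 M), 0 °C
Reagents that add atoms: none
Why: Double intramolecular Friedel–Crafts alkylation, each benzylic cation being captured 5-exo by the resorcinol ring on the neighbouring stereocentre (any tetrahydrofuran from the 1,4-diol re-ionises). The first closure sets the aryl-bearing carbon trans to the vicinal aryl group, and the second can only place its aryl on the convex face of the cis-fused bicyclo[3.3.0]octane, so C5 and C10 follow from the fixed C4b/C9b centres.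

**Step 8**
Reactants: 15 resveratrol triacetate
Product: 16 3,5-di-O-acetylresveratrol [(E)-5-(4-hydroxystyryl)-1,3-phenylene diacetate]
Conditions: Novozym 435 (immobilised Candida antarctica lipase B), n-BuOH, t-BuOMe, 40 °C
Reagents that add atoms: none
Why: Lipase-catalysed regioselective alcoholysis removes only the accessible acetate of the 4-oxystyryl ring; the alkene geometry is untouched.

**Step 9**
Reactants: 14 pallidol di-O-acetate; 16 3,5-di-O-acetylresveratrol
Product: 19 tetra-O-acetyl derivative of the target, via phenoxenium acetate 17 (not isolated), via dienone quinone methide 18 (not isolated)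
Conditions: 16 and PhI(OAc)2 (1.0 equiv each, separate slow additions over 2 h) to 14 (1.5 equiv), HFIP/CH2Cl2 1:1, −30 °C, then 0 °C
Reagents that add atoms: none
Why: Proposed new method: PhI(OAc)2 exchanges reversibly with the phenols present and heterolyses fastest at the styryl-conjugated phenol of 16, giving phenoxenium 17, a vinylogous enolonium whose stilbene carbon next to the diacetoxyphenyl ring (normally nucleophilic) is now electrophilic; a free resorcinol ring of 14 (the two are homotopic, the other arenes being deactivated as acetates) attacks it through C2, the ring position not shielded by the indane, in HFIP where C-alkylation is favoured, giving after O–H loss the non-aromatic dienone 18 with a pendant para-quinone methide; before 18 tautomerises, its dienol terminus C10a adds 5-exo-trig to the quinone methide from the face opposite the C10 aryl group (only that C2 epimer can close) to give the bridged dione with the two new aryl groups trans and the 4-hydroxyphenyl exo, the least hindered closure and the relative configuration of the target; the closest known reaction types are hypervalent-iodine oxidative phenol–arene cross-coupling in fluoroalcohols and the cationic [5+2] cycloaddition of oxidised phenols (quinone monoketal cations) with styrenes that gives bicyclo[3.2.1]octenediones.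

**Step 10**
Reactants: 19 tetra-O-acetyl derivative of the target
Product: 20 target CNP0407321.1
Conditions: NH4OAc, MeOH/H2O 4:1, rt
Reagents that add atoms: none
Why: Ammonium acetate-mediated solvolysis of the four aryl acetates at neutral pH (aryl ester deprotection) avoids alkoxide, which would open the non-enolisable bridged 1,3-diketone by retro-Claisen cleavage, and strong acid, which would promote retro-Michael opening towards the dihydrobenzofuran isomer; no stereocentre is touched.

**Compound list**
1 | 3,5-dimethoxyphenylacetic acid | COc1cc(CC(=O)O)cc(OC)c1 | starting material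
2 | (S)-4-benzyloxazolidin-2-one | O=C1N[C@@H](Cc2ccccc2)CO1 | starting material
3 | 3,5-dimethoxyphenylacetic pivalic anhydride | COc1cc(CC(=O)OC(=O)C(C)(C)C)cc(OC)c1 | intermediate
4 | (S)-4-benzyl-3-[(3,5-dimethoxyphenyl)acetyl]oxazolidin-2-one | COc1cc(CC(=O)N2[C@@H](Cc3ccccc3)COC2=O)cc(OC)c1 | intermediate
5 | lithium Z-enolate of 4 | COc1cc(/C=C(\[O-])N2[C@@H](Cc3ccccc3)COC2=O)cc(OC)c1.[Li+] | intermediate
6 | trichlorotitanium Z-enolate of 4 | COc1cc(/C=C(\O[Ti](Cl)(Cl)Cl)N2[C@@H](Cc3ccccc3)COC2=O)cc(OC)c1 | intermediate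
7 | 3,3'-[(2S,3S)-2,3-bis(3,5-dimethoxyphenyl)butanedioyl]bis[(S)-4-benzyloxazolidin-2-one] | O=C1OC[C@H](Cc2ccccc2)N1C(=O)[C@H](c1cc(OC)cc(OC)c1)[C@@H](c1cc(OC)cc(OC)c1)C(=O)N1[C@@H](Cc2ccccc2)COC1=O | intermediate
8 | S,S'-diethyl (2S,3S)-2,3-bis(3,5-dimethoxyphenyl)butanebis(thioate) | CCSC(=O)[C@H](c1cc(OC)cc(OC)c1)[C@@H](c1cc(OC)cc(OC)c1)C(=O)SCC | intermediate
9 | S,S'-diethyl (2S,3S)-2,3-bis(3,5-dihydroxyphenyl)butanebis(thioate) | CCSC(=O)[C@H](c1cc(O)cc(O)c1)[C@@H](c1cc(O)cc(O)c1)C(=O)SCC | intermediate
10 | 4-acetoxyphenylboronic acid | CC(=O)Oc1ccc(B(O)O)cc1 | starting material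
11 | (2S,3S)-1,4-bis(4-acetoxyphenyl)-2,3-bis(3,5-dihydroxyphenyl)butane-1,4-dione | CC(=O)Oc1ccc(cc1)C(=O)[C@H](c1cc(O)cc(O)c1)[C@@H](c1cc(O)cc(O)c1)C(=O)c1ccc(OC(C)=O)cc1 | intermediate
12 | (2S,3S)-1,4-bis(4-acetoxyphenyl)-2,3-bis(3,5-dihydroxyphenyl)butane-1,4-diol, epimer mixture at C1 and C4 | CC(=O)Oc1ccc(cc1)C(O)[C@H](c1cc(O)cc(O)c1)[C@@H](c1cc(O)cc(O)c1)C(O)c1ccc(OC(C)=O)cc1 | intermediate
13 | monocyclised indanyl carbinol: 3-(4-acetoxyphenyl)-1-[(4-acetoxyphenyl)(hydroxy)methyl]-2-(3,5-dihydroxyphenyl)indane-4,6-diol, C2/C3 aryl groups trans, C1/C2 substituents cis | Oc1cc(cc(O)c1)[C@H]1[C@H](c2ccc(OC(C)=O)cc2)c2c(O)cc(O)cc2[C@H]1C(O)c1ccc(OC(C)=O)cc1 | intermediate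
14 | pallidol di-O-acetate, (4bR,5R,9bR,10R)-5,10-bis(4-acetoxyphenyl)-4b,5,9b,10-tetrahydroindeno[2,1-a]indene-1,3,6,8-tetrol | Oc1cc2[C@H]3[C@H](c4ccc(OC(C)=O)cc4)c4c(O)cc(O)cc4[C@H]3[C@H](c3ccc(OC(C)=O)cc3)c2c(O)c1 | intermediate
15 | resveratrol triacetate | CC(=O)Oc1ccc(/C=C/c2cc(OC(C)=O)cc(OC(C)=O)c2)cc1 | starting material
16 | 3,5-di-O-acetylresveratrol | CC(=O)Oc1cc(/C=C/c2ccc(O)cc2)cc(OC(C)=O)c1 | intermediate
17 | phenoxenium (quinone methide cation) acetate from 16 | O=C1C=CC(=C[CH+]c2cc(OC(C)=O)cc(OC(C)=O)c2)C=C1.CC(=O)[O-] | intermediate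
18 | dienone quinone methide: keto tautomer of the C2-alkylated resorcinol ring of 14 (C2 sp3, C1 carbonyl, C3 enol) carrying CH(3,5-diacetoxyphenyl)–CH=(4-oxocyclohexa-2,5-dienylidene), new chain on the face anti to the C10 aryl | OC1=CC=2[C@H]3[C@H](c4ccc(OC(C)=O)cc4)c4c(O)cc(O)cc4[C@H]3[C@H](c3ccc(OC(C)=O)cc3)C=2C(=O)[C@H]1[C@H](c1cc(OC(C)=O)cc(OC(C)=O)c1)C=C1C=CC(=O)C=C1 | intermediate
19 | tetra-O-acetyl derivative of the target: acetates on the two 4-oxyphenyl groups of the pallidol part and on the 3,5-dioxyphenyl ring of the new bridge; two-carbon bridge anti to the C10 aryl, 4-hydroxyphenyl exo, 3,5-diacetoxyphenyl endo (trans) | O=C1C=C2[C@H]3[C@H](c4ccc(OC(C)=O)cc4)c4c(O)cc(O)cc4[C@H]3[C@H](c3ccc(OC(C)=O)cc3)[C@]23C(=O)[C@H]1[C@H](c1cc(OC(C)=O)cc(OC(C)=O)c1)[C@H]3c1ccc(O)cc1 | intermediate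
20 | CNP0407321.1 | O=C1C=C2[C@H]3[C@H](c4ccc(O)cc4)c4c(O)cc(O)cc4[C@H]3[C@H](c3ccc(O)cc3)[C@]23C(=O)[C@H]1[C@H](c1cc(O)cc(O)c1)[C@H]3c1ccc(O)cc1 | target

**Totals and risks**
Total step count: 10. Longest linear sequence: 9 (steps 1–7, 9, 10).

The three steps most likely to fail are 9, 4 and 2.

Step 9 may fail because the oxidant is consumed by 14, because 16 couples with itself, or because the quinone methide closes on oxygen to give a dihydrobenzofuran. The fallback separates oxidation from C–C bond formation. It sets out from 16, which is oxidised alone with PhI(OAc)2 in MeCN/H2O at 0 °C to the para-quinol 4-hydroxy-4-[(E)-2-(3,5-diacetoxyphenyl)ethenyl]cyclohexa-2,5-dienone F1. F1 is then ionised with TfOH (5 mol%) in HFIP at −20 °C in the presence of 14. Loss of water regenerates the cation of 17 in an oxidant-free, strongly ionising medium, and the same alkylation and ring closure come back to the route at 19.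

Step 4 may fail because BBr3 attacks the thioesters of 8 or closes them onto the arenes. The fallback carries the methyl ethers through to the robust pallidol skeleton. It sets out from 8: twofold Liebeskind–Srogl coupling with 4-methoxyphenylboronic acid (3 equiv, two molecules incorporated) gives (2S,3S)-2,3-bis(3,5-dimethoxyphenyl)-1,4-bis(4-methoxyphenyl)butane-1,4-dione F2. Luche reduction gives the corresponding 1,4-diol F3, and BF3·OEt2 (CH2Cl2, −78 to −20 °C) gives pallidol hexamethyl ether F4. BBr3 then gives pallidol F5. Lipase-catalysed acetylation (Novozym 435, vinyl acetate, t-BuOMe) should acylate only the two unhindered 4-hydroxyphenyl groups, as it does the 4'-OH of resveratrol, and comes back to the route at 14.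

Step 2 may fail through low yield, poor diastereoselectivity or an unexpected facial sense in the titanium-mediated homocoupling of 4 with the electron-rich aryl group. The configuration of 7 is therefore confirmed by X-ray before going on. The fallback drops the auxiliary and sets out from 1. Dianion formation (LiN(iPr)2, 2.2 equiv, THF) and oxidation with I2 (0.5 equiv) join two molecules of 1. After crystallisation away from the meso isomer this gives racemic (2S,3S)/(2R,3R)-2,3-bis(3,5-dimethoxyphenyl)succinic acid F6. Classical resolution by crystallisation with an enantiopure 1-phenylethylamine, then acidification, gives (2S,3S)-2,3-bis(3,5-dimethoxyphenyl)succinic acid F7. Twofold thioesterification (EtSH, EDC, DMAP cat., CH2Cl2, 0 °C) comes back to the route at 8.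

**Further compounds**
F1 | step 9 | 4-hydroxy-4-[(E)-2-(3,5-diacetoxyphenyl)ethenyl]cyclohexa-2,5-dienone | CC(=O)Oc1cc(/C=C/C2(O)C=CC(=O)C=C2)cc(OC(C)=O)c1
F2 | step 4 | (2S,3S)-2,3-bis(3,5-dimethoxyphenyl)-1,4-bis(4-methoxyphenyl)butane-1,4-dione | COc1ccc(cc1)C(=O)[C@H](c1cc(OC)cc(OC)c1)[C@@H](c1cc(OC)cc(OC)c1)C(=O)c1ccc(OC)cc1
F3 | step 4 | (2S,3S)-2,3-bis(3,5-dimethoxyphenyl)-1,4-bis(4-methoxyphenyl)butane-1,4-diol, epimer mixture at C1 and C4 | COc1ccc(cc1)C(O)[C@H](c1cc(OC)cc(OC)c1)[C@@H](c1cc(OC)cc(OC)c1)C(O)c1ccc(OC)cc1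
F4 | step 4 | pallidol hexamethyl ether, (4bR,5R,9bR,10R) | COc1cc2[C@H]3[C@H](c4ccc(OC)cc4)c4c(OC)cc(OC)cc4[C@H]3[C@H](c3ccc(OC)cc3)c2c(OC)c1
F5 | step 4 | pallidol, (4bR,5R,9bR,10R) | Oc1cc2[C@H]3[C@H](c4ccc(O)cc4)c4c(O)cc(O)cc4[C@H]3[C@H](c3ccc(O)cc3)c2c(O)c1
F6 | step 2 | racemic 2,3-bis(3,5-dimethoxyphenyl)succinic acid, 1:1 mixture of the (2S,3S) and (2R,3R) enantiomers, so no single configuration is written | OC(=O)C(c1cc(OC)cc(OC)c1)C(c1cc(OC)cc(OC)c1)C(=O)O
F7 | step 2 | (2S,3S)-2,3-bis(3,5-dimethoxyphenyl)succinic acid | OC(=O)[C@H](c1cc(OC)cc(OC)c1)[C@@H](c1cc(OC)cc(OC)c1)C(=O)O
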